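**Chain share.** At 40.0 h the north-east run holds 75 % of its charge as monomer in chains, the south run 75 % and the east run 75 %, though their charges go from 0.052 M to 0.11 M. I call the mean of these readings the chain share f, the part of the charged free monomer that ends in chains: 75.0 %, with a scatter of 2 percentage points on each reading.

| flask | free monomer | initiator | remark | time |
|---|---|---|---|---|
| north-east | 0.052 M (fed, over 50 min) | 0.50 mM | run made earlier; the fed solution adds 0.20 times the starting volume |  |
| south | 0.094 M (fed, over 50 min) | 0.50 mM | run made earlier; the fed solution adds 0.20 times the starting volume |  |
| east | 0.11 M (fed, over 50 min) | 0.50 mM | run made earlier; the fed solution adds 0.20 times the starting volume |  |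
| theta | 0.050 M (fed, over 50 min) | 0.50 mM | the fed solution adds 0.20 times the starting volume | 40 h |
| epsilon | 0.15 M (fed, over 50 min) | 0.50 mM | the fed solution adds 0.20 times the starting volume | 40 h |

| run | time / h | monomer in chains / % | free monomer / % |
|---|---|---|---|
| north-east | 10.0 | 52 | 46 |
| north-east | 20.0 | 70 | 30 |
| north-east | 30.0 | 70 | 20 |
| north-east | 40.0 | 75 | 14 |
| south | 3.00 | 20 | 78 |
| south | 8.00 | 47 | 46 |
| south | 15.0 | 68 | 30 |
| south | 40.0 | 75 | 16 |
| east | 5.00 | 35 | 64 |
| east | 15.0 | 65 | 33 |
| east | 25.0 | 74 | 20 |
| east | 40.0 | 75 | 16 |

(readings scatter by 2 percentage points)

- every charge counts on the volume at the start, and the solution that is fed holds the whole dose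
- the average divides the monomer in chains by the number of chains begun, living and dead together
- what was read earlier has a scatter of 2 percentage points, one standard deviation
- what may be going on: free monomer + initiator -> living end + monomer in chains; free monomer + living end -> monomer in chains + living end; free monomer -> uncatalysed product; living end -> dead end
- the earlier runs do not show the number of chains; that part of a forecast is a guess

1. which of the two ends with the longer chains by the average number of monomer units in a chain (chains begun, living or dead) ("neither" if they lie within 10 %) (theta / epsilon / neither)
2. average number of monomer units in a chain (chains begun, living or dead) at the end, theta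
3. average number of monomer units in a chain (chains begun, living or dead) at the end, epsilon

**Two routes.** Take one moment, with free monomer at concentration F and living ends at concentration L. Growth consumes free monomer at rate kg·L·F, and the uncatalysed step at ku·F, where kg and ku are rate constants. Their ratio, a selectivity, is kg·L/ku, and F cancels. That fits a share that does not follow the monomer charge. L comes from the initiator, which stood at 0.50 mM in these runs, so I carry f at that initiator charge.

**The drift.** Living ends die, so wherever they die faster than initiator makes new ones, L falls and the ratio falls with it. The east run fits this as a reading: from 25.0 h to 40.0 h monomer in chains goes from 74 % to 75 %, while free monomer goes from 20 % to 16 %. Within the scatter, the east run's share has flattened by then.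

**My reckoning.** The average length is monomer in chains over chains begun, f·charge/initiator. The runs do not show the number of chains, so I guess one chain per initiator charged. Theta gives 75.0 and epsilon 225, though epsilon's charge lies beyond the runs.

**The forecast.** It says epsilon, with 77 (65 to 100) for theta and 225 (190 to 265) for epsilon. Its theta figure stands above mine, “perhaps slightly more if initiation is incomplete at low monomer”.

**Result.** Theta ends at 74.9 and epsilon at 226, so epsilon has the longer chains, on these steps:

    free monomer + initiator → living end + monomer in chains (k = 0.195 L mol⁻¹ min⁻¹)
    free monomer + living end → monomer in chains + living end, rate k2*[living end]*[free monomer] (k = 5.88 L mol⁻¹ min⁻¹)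
    free monomer → uncatalysed product (k = 9.44 × 10⁻⁵ min⁻¹)
    living end → dead end (k = 0.00155 min⁻¹)

**Second flask.** At 40.0 h theta holds 74.8 % as monomer in chains and epsilon 75.4 %, beside the carried f of 75.0 %. Now take theta with initiator at 1.3 × 10⁻⁴ M: f gives 288, but that neighbour flask ends at 120, and f was read at 0.50 mM. That flask holds 31.1 % as monomer in chains, which in the same ratio gives 120.

The numbers in the tables come from a simulation on assumed constants; scatter was added.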